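The dihydrofuran ring is disconnected at O1–C2, and behind it at C2–C3, back to 5-acetylsalicylaldehyde and a four-carbon allylic sulfonium ylide. In one flask the chiral ylide adds to the formyl carbon (future C3), the betaine closes to a trans vinyl oxirane, and the ortho phenoxide O1 opens this temporary ring at its allylic carbon C2 with inversion: two rings close in sequence and C2, C3 and the trans relationship are set. The step exploits the ortho placement of O1 and C3 on the benzene ring and the trans C2-alkenyl/C3-oxygen pattern of the five-membered ring. Ketone transfer hydrogenation, double acylation and allylic oxidation of the isopropenyl methyl group complete the target.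

Key step: step 4

Remark: atom labels O1, C2, C3 follow the 2,3-dihydro-1-benzofuran numbering of the target, and compounds 1, 4, 6 and 10 are taken as catalogue chemicals.

Step 1
Reactants: 1 (2S,5S)-hexane-2,5-diol
Product: 2 (2S,5S)-hexane-2,5-diyl dimethanesulfonate
Conditions: MsCl, Et3N, CH2Cl2, 0 °C
Reagents that add atoms: methanesulfonyl chloride, CS(=O)(=O)Cl
Why: Mesylation takes place at oxygen, so both (S)-carbinol centres are kept while the hydroxyl groups become leaving groups.

Step 2
Reactants: 2 (2S,5S)-hexane-2,5-diyl dimethanesulfonate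
Product: 3 (2R,5R)-2,5-dimethylthiolane
Conditions: Na2S·9H2O, DMSO, rt to 40 °C
Reagents that add atoms: sodium sulfide, [Na+].[Na+].[S-2]
Why: Double SN2 thioetherification, in which sulfide displaces one mesylate and the thiolate closes the ring (5-exo-tet), inverts both centres and should turn the (2S,5S)-dimesylate into the (2R,5R)-thiolane.

Step 3
Reactants: 3 (2R,5R)-2,5-dimethylthiolane; 4 3-bromo-2-methylprop-1-ene
Product: 5 (2R,5R)-2,5-dimethyl-1-(2-methylprop-2-en-1-yl)thiolan-1-ium tetrafluoroborate
Conditions: AgBF4, CH2Cl2, 0 °C to rt, dark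
Reagents that add atoms: silver tetrafluoroborate (AgBF4), [Ag+].F[B-](F)(F)F
Why: S-Alkylation of the sulfide by the allylic bromide is driven by precipitation of AgBr, and the twofold symmetry of 3 makes both sulfur lone pairs equivalent, so a single sulfonium salt should form.

Step 4
Reactants: 6 5-acetyl-2-hydroxybenzaldehyde; 5 (2R,5R)-2,5-dimethyl-1-(2-methylprop-2-en-1-yl)thiolan-1-ium tetrafluoroborate
Product: 8 (2R,3S)-5-acetyl-2-(prop-1-en-2-yl)-2,3-dihydro-1-benzofuran-3-ol, via trans-vinyl oxirane 7 (not isolated)
Conditions: NaOH (2.5 equiv), t-BuOH/H2O 9:1, 0 °C to rt; then 50 °C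
Reagents that add atoms: none
Why: Corey–Chaykovsky epoxidation relayed into an intramolecular phenoxide epoxide opening, the sulfur-ylide annulation known to convert salicylaldehydes into 2,3-dihydrobenzofuran-3-ols: hydroxide generates the phenoxide of 6 and the allylic ylide of 5, the ylide carbon adds to the formyl carbon (C2–C3 bond), the betaine alkoxide expels thiolane 3 to give trans-oxirane 7, and on warming the ortho phenoxide O1 attacks the allylic oxirane carbon to form the O1–C2 bond. The oxirane closes by 3-exo-tet displacement and the dihydrofuran ring by 5-endo opening of the epoxide at its vinyl-activated carbon, the only position O1 can reach, since attack at benzylic C3 would need a four-membered ring and attack at the alkene terminus a seven-membered one. C3 is set in the ylide addition by the twofold-symmetric (2R,5R)-thiolane, whose ylide should hold the isopropenyl group syn to the sulfur lone pair and be attacked on the face remote from the adjacent ring methyl group, which, with reversible betaine formation favouring the anti betaine, should give the (2S,3S)-trans-oxirane. C2 is then set by stereospecific inversion in the O1–C2 bond formation, so that the trans-oxirane is translated into the (2R,3S)-trans-dihydrobenzofuran. The step needs aldehyde-over-ketone chemoselectivity, secured by the greater electrophilicity of the formyl group and by the para-oxido substituent that deactivates the acetyl group towards addition and enolisation, and it needs oxirane closure to outrun direct displacement of the sulfonium group by the phenoxide (which would give the cis isomer), secured by the far higher nucleophilicity and proximity of the alkoxide.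

Step 5
Reactants: 8 (2R,3S)-5-acetyl-2-(prop-1-en-2-yl)-2,3-dihydro-1-benzofuran-3-ol
Product: 9 (2R,3S)-5-[(1R)-1-hydroxyethyl]-2-(prop-1-en-2-yl)-2,3-dihydro-1-benzofuran-3-ol
Conditions: RuCl(p-cymene)[(R,R)-TsDPEN] (1 mol %), HCO2Na, H2O/MeOH 1:1, 40 °C
Reagents that add atoms: none
Why: Noyori–Ikariya asymmetric transfer hydrogenation with the (R,R)-TsDPEN ruthenium hydride should reduce the aryl methyl ketone to the (R)-1-arylethanol under catalyst control, independent of the remote ring stereocentres, and should leave the 1,1-disubstituted alkene and the C3 carbinol untouched in the near-neutral formate medium.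

Step 6
Reactants: 9 (2R,3S)-5-[(1R)-1-hydroxyethyl]-2-(prop-1-en-2-yl)-2,3-dihydro-1-benzofuran-3-ol; 10 3-methylbutanoic anhydride
Product: 11 (1R)-1-[(2R,3S)-3-(3-methylbutanoyloxy)-2-(prop-1-en-2-yl)-2,3-dihydro-1-benzofuran-5-yl]ethyl 3-methylbutanoate
Conditions: Et3N, DMAP (cat.), CH2Cl2, 0 °C to rt
Reagents that add atoms: none
Why: DMAP-catalysed acylation of both secondary benzylic alcohols takes place at oxygen, with retention at C3 and at the side-chain carbinol, and is placed before the enal is made because the enal would be sensitive to nucleophilic catalysts.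

Step 7
Reactants: 11 (1R)-1-[(2R,3S)-3-(3-methylbutanoyloxy)-2-(prop-1-en-2-yl)-2,3-dihydro-1-benzofuran-5-yl]ethyl 3-methylbutanoate
Product: 13 (1R)-1-[(2R,3S)-3-(3-methylbutanoyloxy)-2-(3-oxoprop-1-en-2-yl)-2,3-dihydro-1-benzofuran-5-yl]ethyl 3-methylbutanoate, via allylic alcohol 12 (not isolated)
Conditions: SeO2 (0.5 equiv), t-BuOOH, CH2Cl2, rt; then MnO2, CH2Cl2, rt
Reagents that add atoms: tert-butyl hydroperoxide, CC(C)(C)OO (oxygen transferred through catalytic SeO2)
Why: Riley allylic oxidation (ene reaction, then [2,3]-sigmatropic shift of the allylseleninic acid) should attack the methyl group of the 1,1-disubstituted alkene in preference to the methine C2–H, and MnO2 should then oxidise only the primary allylic alcohol 12 to the enal, both benzylic oxygens being acylated and no stereocentre being touched.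

Compound list
1 | (2S,5S)-hexane-2,5-diol | C[C@H](O)CC[C@H](C)O | starting material
2 | (2S,5S)-hexane-2,5-diyl dimethanesulfonate | C[C@H](OS(C)(=O)=O)CC[C@H](C)OS(C)(=O)=O | intermediate
3 | (2R,5R)-2,5-dimethylthiolane | C[C@@H]1CC[C@@H](C)S1 | intermediate
4 | 3-bromo-2-methylprop-1-ene | C=C(C)CBr | starting material
5 | (2R,5R)-2,5-dimethyl-1-(2-methylprop-2-en-1-yl)thiolan-1-ium tetrafluoroborate | C[C@@H]1CC[C@@H](C)[S+]1CC(C)=C.F[B-](F)(F)F | intermediate
6 | 5-acetyl-2-hydroxybenzaldehyde | CC(=O)c1ccc(O)c(C=O)c1 | starting material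
7 | (2S,3S)-2-(5-acetyl-2-hydroxyphenyl)-3-(prop-1-en-2-yl)oxirane (trans-vinyl oxirane, present as its phenoxide) | CC(=C)[C@@H]1O[C@H]1c1cc(C(C)=O)ccc1O | intermediate
8 | (2R,3S)-5-acetyl-2-(prop-1-en-2-yl)-2,3-dihydro-1-benzofuran-3-ol | CC(=C)[C@H]1Oc2ccc(C(C)=O)cc2[C@@H]1O | intermediate
9 | (2R,3S)-5-[(1R)-1-hydroxyethyl]-2-(prop-1-en-2-yl)-2,3-dihydro-1-benzofuran-3-ol | CC(=C)[C@H]1Oc2ccc([C@@H](C)O)cc2[C@@H]1O | intermediate
10 | 3-methylbutanoic anhydride (isovaleric anhydride) | CC(C)CC(=O)OC(=O)CC(C)C | starting material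
11 | (1R)-1-[(2R,3S)-3-(3-methylbutanoyloxy)-2-(prop-1-en-2-yl)-2,3-dihydro-1-benzofuran-5-yl]ethyl 3-methylbutanoate | CC(=C)[C@H]1Oc2ccc([C@@H](C)OC(=O)CC(C)C)cc2[C@@H]1OC(=O)CC(C)C | intermediate
12 | (1R)-1-[(2R,3S)-2-(3-hydroxyprop-1-en-2-yl)-3-(3-methylbutanoyloxy)-2,3-dihydro-1-benzofuran-5-yl]ethyl 3-methylbutanoate (allylic alcohol) | C=C(CO)[C@H]1Oc2ccc([C@@H](C)OC(=O)CC(C)C)cc2[C@@H]1OC(=O)CC(C)C | intermediate
13 | (1R)-1-[(2R,3S)-3-(3-methylbutanoyloxy)-2-(3-oxoprop-1-en-2-yl)-2,3-dihydro-1-benzofuran-5-yl]ethyl 3-methylbutanoate | C=C(C=O)[C@H]1Oc2ccc([C@@H](C)OC(=O)CC(C)C)cc2[C@@H]1OC(=O)CC(C)C | target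

Total step count: 7.
Longest linear sequence: 7 steps (steps 1 to 7, through the sulfonium reagent). From aldehyde 6 the sequence is 4 steps.

Steps most likely to fail

Step 4 (key step). The phenoxide may be O-allylated by the sulfonium salt before the ylide forms. Facial control in the ylide addition to the deactivated phenoxide-aldehyde may be incomplete. The benzylic C3–O bond of the oxirane may ionise through the ortho-quinone methide before ring closure, which would erode the configuration at C3. The fallback replaces the ylide chemistry by olefin epoxidation; it sets out from 6 and comes back at 8. Compound 6 is silylated (TIPSCl, imidazole, DMF) to 5-acetyl-2-[(triisopropylsilyl)oxy]benzaldehyde F1. Horner–Wadsworth–Emmons olefination of the formyl group with diethyl (2-methylprop-2-en-1-yl)phosphonate (n-BuLi, THF, −78 °C to rt) should give 1-{3-[(1E)-3-methylbuta-1,3-dien-1-yl]-4-[(triisopropylsilyl)oxy]phenyl}ethan-1-one F2. Shi epoxidation with the L-fructose-derived ketone (KHSO5 as Oxone, K2CO3, MeCN/dimethoxymethane/H2O, 0 °C) should epoxidise the trans-disubstituted styrenyl alkene in preference to the 1,1-disubstituted one and give 1-{3-[(2S,3S)-3-(prop-1-en-2-yl)oxiran-2-yl]-4-[(triisopropylsilyl)oxy]phenyl}ethan-1-one F3. TBAF (THF, 0 °C to rt) then removes the silyl group, and the liberated phenoxide closes the O1–C2 bond by the same epoxide opening to give 8.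

Step 7. The ene step may attack the allylic C2–H instead of the methyl group, the oxidation may run on past the aldehyde, or the benzylic esters may ionise in the mildly acidic selenium medium. The fallback sets out from 11 and comes back at 13. Ene-type allylic chlorination of the isopropenyl group (N-chlorosuccinimide, PhSeCl cat., CH2Cl2, rt) should give (1R)-1-[(2R,3S)-2-(3-chloroprop-1-en-2-yl)-3-(3-methylbutanoyloxy)-2,3-dihydro-1-benzofuran-5-yl]ethyl 3-methylbutanoate F4. Kornblum-type oxidation of the allylic chloride with N-methylmorpholine N-oxide (KI cat., MeCN, rt) should give enal 13.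

Step 5. The ruthenium hydride may reversibly dehydrogenate the C3 carbinol, which would epimerise C2 and C3 through the benzofuran-3-one, or the benzylic C3 alcohol may dehydrate to the benzofuran. The fallback replaces catalyst-controlled reduction by enzymatic resolution; it sets out from 8 and comes back at 11. NaBH4 (MeOH, 0 °C) reduces the ketone without selectivity to (2R,3S)-5-(1-hydroxyethyl)-2-(prop-1-en-2-yl)-2,3-dihydro-1-benzofuran-3-ol F5, as both epimers at the side-chain carbinol. Acylation with Candida antarctica lipase B and anhydride 10 (MTBE, rt) should esterify only the (R)-configured 1-arylethanol epimer, giving (1R)-1-[(2R,3S)-3-hydroxy-2-(prop-1-en-2-yl)-2,3-dihydro-1-benzofuran-5-yl]ethyl 3-methylbutanoate F6, which is separated from the unreacted (S)-epimer. Acylation of the C3 hydroxyl of F6 with 10 (Et3N, DMAP, CH2Cl2) gives 11.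

Further compounds
F1 | step 4 | 5-acetyl-2-[(triisopropylsilyl)oxy]benzaldehyde | CC(=O)c1ccc(O[Si](C(C)C)(C(C)C)C(C)C)c(C=O)c1
F2 | step 4 | 1-{3-[(1E)-3-methylbuta-1,3-dien-1-yl]-4-[(triisopropylsilyl)oxy]phenyl}ethan-1-one | CC(=O)c1ccc(O[Si](C(C)C)(C(C)C)C(C)C)c(/C=C/C(C)=C)c1
F3 | step 4 | 1-{3-[(2S,3S)-3-(prop-1-en-2-yl)oxiran-2-yl]-4-[(triisopropylsilyl)oxy]phenyl}ethan-1-one | CC(=C)[C@@H]1O[C@H]1c1cc(C(C)=O)ccc1O[Si](C(C)C)(C(C)C)C(C)C
F4 | step 7 | (1R)-1-[(2R,3S)-2-(3-chloroprop-1-en-2-yl)-3-(3-methylbutanoyloxy)-2,3-dihydro-1-benzofuran-5-yl]ethyl 3-methylbutanoate | C=C(CCl)[C@H]1Oc2ccc([C@@H](C)OC(=O)CC(C)C)cc2[C@@H]1OC(=O)CC(C)C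
F5 | step 5 | (2R,3S)-5-(1-hydroxyethyl)-2-(prop-1-en-2-yl)-2,3-dihydro-1-benzofuran-3-ol (both epimers at the side-chain carbinol) | CC(=C)[C@H]1Oc2ccc(C(C)O)cc2[C@@H]1O
F6 | step 5 | (1R)-1-[(2R,3S)-3-hydroxy-2-(prop-1-en-2-yl)-2,3-dihydro-1-benzofuran-5-yl]ethyl 3-methylbutanoate | CC(=C)[C@H]1Oc2ccc([C@@H](C)OC(=O)CC(C)C)cc2[C@@H]1O
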